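(The runs are simulated from invented constants; scatter was added.)

No constants are known for this flask, so we read one from the two runs.

| setting | Monday's | Sunday's | flask |
|---|---|---|---|
| substrate | 0.40 M | 0.40 M | 0.40 M |
| partner | 0.44 M | 0.44 M | 0.440 M |
| free catalyst | 20 mM | 20 mM | 20 mM |
| added ligand | 44 mM | 67 mM | 89 mM |
| remark | run made earlier | run made earlier |  |

| run | time / min | product / % | substrate / % |
|---|---|---|---|
| Monday's | 3.00 | 1 | 96 |
| Monday's | 10.0 | 0 | 92 |
| Monday's | 15.0 | 3 | 88 |
| Monday's | 25.0 | 5 | 81 |
| Monday's | 40.0 | 7 | 73 |
| Monday's | 50.0 | 10 | 67 |
| Monday's | 60.0 | 12 | 66 |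
| Sunday's | 3.00 | 2 | 95 |
| Sunday's | 10.0 | 2 | 91 |
| Sunday's | 15.0 | 2 | 87 |
| Sunday's | 25.0 | 5 | 80 |
| Sunday's | 40.0 | 9 | 74 |
| Sunday's | 50.0 | 5 | 70 |
| Sunday's | 60.0 | 9 | 66 |

(each reading ± 1.5 percentage points)

* factor on the rate of making product when 50% of the substrate are converted if partner is charged twice over
* factor on the rate when 50% of the substrate are converted if free catalyst is charged at 4.0 mM instead

- what was read earlier has a scatter of 1.5 percentage points, one standard deviation
- no earlier run changes the charge of free catalyst; that part of a forecast is a guess
- no earlier run changes the charge of partner; that part of a forecast is a guess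

At 60.0 min, substrate stands at 66% in Monday's run and 66% in Sunday's run, and product at 12% and 9%. So product trails the lost substrate. Pooling both runs, we read the capture odds, product over lost substrate that is not product, as 0.447.

Our reckoning supposes a fork: lost substrate either reaches product by a step that needs free catalyst or goes elsewhere. Then the odds and the substrate loss both scale with free catalyst. At 4.0 mM, the charge ratio is 0.200 and the odds become 0.0894. The share reaching product falls from 30.9% to 8.20%. The rate factor is the charge ratio times that fall, 0.0531. Partner was never varied, so we guess it joins after the fork and take a factor of 1 for doubling it.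

The forecast gave 2.2 for doubled partner and 0.2 for the smaller charge of free catalyst, the second with the words “First order gives 0.2”.

The simulation gives 1.04 and 0.0422. Our 0.0531 stands above the second, which lies near the square of the charge ratio, 0.0400.

    free catalyst + added ligand ⇌ idle complex (K = 21.0 /M, k = 0.400 /M/min)
    open intermediate → decomposed reagent (k = 0.0410 /min)
    free catalyst + open intermediate ⇌ catalyst intermediate (K = 15.0 /M, k = 2.20 /M/min)
    substrate + free catalyst → free catalyst + open intermediate (k = 0.540 /M/min)
    partner + catalyst intermediate → free catalyst + product (k = 4.50 /M/min)

In this flask substrate fed open intermediate, which stood at 7.56% at 25.0 min, while added ligand drew free catalyst into the idle complex, an off-cycle form, with 41.9% free, 56.8% idle and 1.22% as catalyst intermediate at 50.0 min. Open intermediate went on to product and decomposed reagent, and at 500 min, with 11.3% of the substrate left, the share 30.9% from our capture odds of 0.447 puts product at 27.4% of the substrate charged, where this flask held 25.7%.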